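The flavone is cut at the three bonds that meet around ring C: C4a–C4, C4–C3 and O1–C2. C4 bears nothing but its carbonyl oxygen. It is flanked by C4a of the fully substituted ring A and by the C3–C2 unit that holds ring B, so it is supplied as carbon monoxide. One palladium-catalysed operation joins three components and closes the pyranone. They are an ortho-iodophenol (ring A, four methoxy groups, iodine next to the only hydroxyl), CO, and a terminal arylacetylene (ring B, 3'-oxygen masked as benzyl ether). Each aromatic partner is made as a single regioisomer, its substitution sites fixed by symmetry, matched directing groups or a lone free C–H. Hydrogenolysis ends the route.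

Key step: step 11

Remarks on the chemistry: ring B is built from 2,6-dimethoxyphenol because halogenation of 2,3,6-trimethoxyphenol would be steered para to its free hydroxyl group (the future C6') and its ethers offer no clear bias between the two open positions; the push–pull double bond of the enaminone formed in the key step is drawn E, is configurationally labile and has no bearing on the outcome.

**Ring A (steps 1–4)**

Step 1
Reactants: 1 2,3,4-trimethoxybenzaldehyde
Product: 3 2,3,4-trimethoxyphenol, via aryl formate 2 (not isolated)
Conditions: 30% aq. H2O2, cat. H2SO4, MeOH, rt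
Reagents that add atoms: hydrogen peroxide OO
Why: Acid-catalysed Dakin oxidation (Baeyer–Villiger-type aryl migration): the electron-rich aryl group shifts from the peroxyhemiacetal carbon to oxygen, and formate 2 is methanolysed in the same flask.

Step 2
Reactants: 3 2,3,4-trimethoxyphenol
Product: 4 1,2,3,4-tetramethoxybenzene
Conditions: MeI, K2CO3, acetone, reflux
Reagents that add atoms: iodomethane CI
Why: Williamson ether synthesis, in which the phenoxide is the only nucleophile present and attacks an unhindered SN2 electrophile.

Step 3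
Reactants: 4 1,2,3,4-tetramethoxybenzene
Product: 7 2,3,4,5-tetramethoxyphenol, via aryllithium 5 (not isolated), via dimethyl arylboronate 6 (not isolated)
Conditions: n-BuLi, TMEDA, THF, 0 °C → rt; B(OMe)3, −78 °C → rt; AcOH, 30% aq. H2O2, 0 °C → rt
Reagents that add atoms: hydrogen peroxide OO (oxygen of 7); n-butyllithium [Li]CCCC (lithium of 5 only); trimethyl borate COB(OC)OC (boron and its methoxy groups in 6 only)
Why: Directed ortho-metalation, borylation and peroxide-induced 1,2-aryl shift from boron to oxygen: the two ring C–H bonds of 4 are equivalent by symmetry and each sits next to a coordinating methoxy group, so only one aryllithium can form, and the weakly acidic peroxide medium spares the oxidation-prone phenol.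

Step 4
Reactants: 7 2,3,4,5-tetramethoxyphenol
Product: 8 2-iodo-3,4,5,6-tetramethoxyphenol
Conditions: NIS (1.0 equiv), MeCN, 0 °C, dark
Reagents that add atoms: N-iodosuccinimide O=C1CCC(=O)N1I
Why: Electrophilic aromatic iodination: the only ring C–H of 7 is ortho to the hydroxyl group and para to a methoxy group, so a mild iodonium source at low temperature should suffice and no regioisomer is possible.

**Ring B (steps 5–10)**

Step 5
Reactants: 9 2,6-dimethoxyphenol
Product: 10 2-benzyloxy-1,3-dimethoxybenzene
Conditions: BnBr, K2CO3, DMF, 60 °C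
Reagents that add atoms: benzyl bromide BrCc1ccccc1
Why: Williamson ether synthesis, in which the flanked phenoxide still reacts cleanly with the reactive benzylic halide in a dipolar aprotic solvent.

Step 6
Reactants: 10 2-benzyloxy-1,3-dimethoxybenzene
Product: 12 3-benzyloxy-1,5-dibromo-2,4-dimethoxybenzene, via monobromide 11 (not isolated)
Conditions: NBS (2.2 equiv), MeCN, 0 → 40 °C, dark
Reagents that add atoms: N-bromosuccinimide O=C1CCC(=O)N1Br
Why: Twofold electrophilic aromatic bromination: in 10 and again in 11 the open position ortho to one outer methoxy group and para to the other is by far the most activated, whereas the position para to the benzyloxy group is fed only by an ether oxygen twisted out of conjugation by its two neighbours, so the symmetric 1,5-dibromide should result.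

Step 7
Reactants: 12 3-benzyloxy-1,5-dibromo-2,4-dimethoxybenzene
Product: 15 3-benzyloxy-5-bromo-2,4-dimethoxyphenol, via bromoaryllithium 13 (not isolated), via dimethyl bromoarylboronate 14 (not isolated)
Conditions: n-BuLi (1.0 equiv), THF, −78 °C; B(OMe)3, −78 °C → rt; AcOH, 30% aq. H2O2, 0 °C → rt
Reagents that add atoms: hydrogen peroxide OO (oxygen of 15); n-butyllithium [Li]CCCC (lithium of 13 only); trimethyl borate COB(OC)OC (boron and its methoxy groups in 14 only)
Why: Bromine–lithium exchange, borylation and oxidation: the two bromine atoms of 12 are equivalent by symmetry, so one equivalent of n-BuLi can give only one aryllithium, the exchange at −78 °C outruns benzylic deprotonation, and the new oxygen ends up where the 5'-methoxy group is needed.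

Step 8
Reactants: 15 3-benzyloxy-5-bromo-2,4-dimethoxyphenol
Product: 16 3-benzyloxy-1-bromo-2,4,5-trimethoxybenzene
Conditions: MeI, K2CO3, acetone, reflux
Reagents that add atoms: iodomethane CI
Why: Williamson ether synthesis on the only free hydroxyl group, which leaves the aryl bromide and the benzyl ether untouched.

Step 9
Reactants: 16 3-benzyloxy-1-bromo-2,4,5-trimethoxybenzene; 17 trimethylsilylacetylene
Product: 18 [(3-benzyloxy-2,4,5-trimethoxyphenyl)ethynyl]trimethylsilane
Conditions: PdCl2(PhCN)2 (3 mol %), P(t-Bu)3 (6 mol %), CuI (2 mol %), i-Pr2NH, dioxane, rt → 45 °C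
Reagents that add atoms: none
Why: Sonogashira coupling, in which the bulky electron-rich phosphine speeds oxidative addition into the electron-rich, ortho-substituted C–Br bond and the silyl cap prevents a second coupling at the alkyne.

Step 10
Reactants: 18 [(3-benzyloxy-2,4,5-trimethoxyphenyl)ethynyl]trimethylsilane
Product: 19 3-benzyloxy-1-ethynyl-2,4,5-trimethoxybenzene
Conditions: K2CO3 (0.2 equiv), MeOH, rt
Reagents that add atoms: none
Why: Base-catalysed protodesilylation, in which methoxide attacks silicon, the released acetylide is protonated by methanol and all ether groups are inert.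

**Union and deprotection (steps 11–12)**

Step 11
Reactants: 8 2-iodo-3,4,5,6-tetramethoxyphenol; 19 3-benzyloxy-1-ethynyl-2,4,5-trimethoxybenzene; 20 carbon monoxide
Product: 23 3'-benzyloxy-5,6,7,8,2',4',5'-heptamethoxyflavone (3'-O-benzyl agehoustin C), via hydroxyaryl ynone 21 (not isolated), via enaminone 22 (not isolated)
Conditions: PdCl2(PPh3)2 (5 mol %), CO (20 bar), Et2NH, 120 °C, autoclave
Reagents that add atoms: diethylamine CCNCC (nitrogen and ethyl groups of 22 only, released again on ring closure)
Why: Zerovalent palladium, formed in situ from the divalent precatalyst, inserts into the C–I bond of 8, CO migratory insertion gives the aroylpalladium iodide, and the acetylide generated from 19 by the amine is transferred to palladium and reductively eliminated, which forms C4a–C4 and C4–C3 in ynone 21. Diethylamine adds in conjugate fashion to 21 to give enaminone 22, the C8a hydroxyl attacks C2 of 22, and expulsion of the amine forms O1–C2, so ring C closes by a 6-endo-trig addition–elimination. The closest known reaction type is the carbonylative Sonogashira annulation of ortho-iodophenols with terminal arylacetylenes in a secondary amine, an established flavone synthesis. No stereocentre is created. The step needs CO uptake before alkynylation, which is secured by 20 bar of CO, the omission of a copper co-catalyst and the electron-rich aryl group that migrates readily to bound CO, and it needs six-membered instead of 5-exo (aurone) closure, which is secured because in 22 only C2 is electrophilic. Positional selectivity in ring A is built into 8, whose iodine stands ortho to the only hydroxyl group.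

Step 12
Reactants: 23 3'-O-benzyl agehoustin C
Product: 24 agehoustin C (3'-hydroxy-5,6,7,8,2',4',5'-heptamethoxyflavone)
Conditions: H2 (1 atm), 10% Pd/C, EtOAc–MeOH, rt
Reagents that add atoms: none
Why: Catalytic hydrogenolysis of a benzyl aryl ether, run at room temperature and one atmosphere so that the C2–C3 double bond of the pyranone (a vinylogous ester) and the seven methyl ethers should persist.

**Compound list**

1 | 2,3,4-trimethoxybenzaldehyde | COc1ccc(C=O)c(OC)c1OC | starting material
2 | 2,3,4-trimethoxyphenyl formate (not isolated) | COc1ccc(OC=O)c(OC)c1OC | intermediate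
3 | 2,3,4-trimethoxyphenol | COc1ccc(O)c(OC)c1OC | intermediate
4 | 1,2,3,4-tetramethoxybenzene | COc1ccc(OC)c(OC)c1OC | intermediate
5 | (2,3,4,5-tetramethoxyphenyl)lithium (not isolated) | [Li]c1cc(OC)c(OC)c(OC)c1OC | intermediate
6 | dimethyl (2,3,4,5-tetramethoxyphenyl)boronate (not isolated) | COB(OC)c1cc(OC)c(OC)c(OC)c1OC | intermediate
7 | 2,3,4,5-tetramethoxyphenol | Oc1cc(OC)c(OC)c(OC)c1OC | intermediate
8 | 2-iodo-3,4,5,6-tetramethoxyphenol | Oc1c(I)c(OC)c(OC)c(OC)c1OC | intermediate
9 | 2,6-dimethoxyphenol | COc1cccc(OC)c1O | starting material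
10 | 2-benzyloxy-1,3-dimethoxybenzene | COc1cccc(OC)c1OCc1ccccc1 | intermediate
11 | 2-benzyloxy-4-bromo-1,3-dimethoxybenzene (not isolated) | COc1ccc(Br)c(OC)c1OCc1ccccc1 | intermediate
12 | 3-benzyloxy-1,5-dibromo-2,4-dimethoxybenzene | COc1c(Br)cc(Br)c(OC)c1OCc1ccccc1 | intermediate
13 | (3-benzyloxy-5-bromo-2,4-dimethoxyphenyl)lithium (not isolated) | [Li]c1cc(Br)c(OC)c(OCc2ccccc2)c1OC | intermediate
14 | dimethyl (3-benzyloxy-5-bromo-2,4-dimethoxyphenyl)boronate (not isolated) | COB(OC)c1cc(Br)c(OC)c(OCc2ccccc2)c1OC | intermediate
15 | 3-benzyloxy-5-bromo-2,4-dimethoxyphenol | Oc1cc(Br)c(OC)c(OCc2ccccc2)c1OC | intermediate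
16 | 3-benzyloxy-1-bromo-2,4,5-trimethoxybenzene | COc1cc(Br)c(OC)c(OCc2ccccc2)c1OC | intermediate
17 | trimethylsilylacetylene | C#C[Si](C)(C)C | starting material
18 | [(3-benzyloxy-2,4,5-trimethoxyphenyl)ethynyl]trimethylsilane | C[Si](C)(C)C#Cc1cc(OC)c(OC)c(OCc2ccccc2)c1OC | intermediate
19 | 3-benzyloxy-1-ethynyl-2,4,5-trimethoxybenzene | C#Cc1cc(OC)c(OC)c(OCc2ccccc2)c1OC | intermediate
20 | carbon monoxide | [C-]#[O+] | starting material
21 | 3-(3-benzyloxy-2,4,5-trimethoxyphenyl)-1-(2-hydroxy-3,4,5,6-tetramethoxyphenyl)prop-2-yn-1-one (not isolated) | COc1cc(C#CC(=O)c2c(O)c(OC)c(OC)c(OC)c2OC)c(OC)c(OCc2ccccc2)c1OC | intermediate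
22 | (E)-3-(3-benzyloxy-2,4,5-trimethoxyphenyl)-3-(diethylamino)-1-(2-hydroxy-3,4,5,6-tetramethoxyphenyl)prop-2-en-1-one (not isolated) | CCN(CC)/C(=C/C(=O)c1c(O)c(OC)c(OC)c(OC)c1OC)c1cc(OC)c(OC)c(OCc2ccccc2)c1OC | intermediate
23 | 3'-benzyloxy-5,6,7,8,2',4',5'-heptamethoxyflavone | COc1cc(-c2cc(=O)c3c(OC)c(OC)c(OC)c(OC)c3o2)c(OC)c(OCc2ccccc2)c1OC | intermediate
24 | agehoustin C, 3'-hydroxy-5,6,7,8,2',4',5'-heptamethoxyflavone | COc1cc(-c2cc(=O)c3c(OC)c(OC)c(OC)c(OC)c3o2)c(OC)c(O)c1OC | target

Total step count: 12.
Longest linear sequence: 8 steps (steps 5–12, from 2,6-dimethoxyphenol). The ring A branch contributes steps 1–4.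

**Steps most likely to fail**

1. **Step 11.**
   - Diethylamine may capture the aroylpalladium intermediate (aminocarbonylation).
   - The alkyne may couple without CO uptake, with subsequent closure to a benzofuran.
   - The very electron-rich ring may lose its iodine reductively.

   Fallback: a Baker–Venkataraman construction of ring C, which sets out from 7 and 16 and rejoins the route at 23. Phenol 7 is C-acetylated at its only free position (Ac2O, BF3·OEt2, 60 °C, Fries-type acylation) to 1-(2-hydroxy-3,4,5,6-tetramethoxyphenyl)ethanone F1. Bromide 16 is converted with Mg turnings in THF into (3-benzyloxy-2,4,5-trimethoxyphenyl)magnesium bromide F2. Quenching with CO2 and then dilute HCl gives 3-benzyloxy-2,4,5-trimethoxybenzoic acid F3. EDC and DMAP in CH2Cl2 join F1 and F3 to the 2-acetyl-3,4,5,6-tetramethoxyphenyl ester F4. KOH in pyridine at 50 °C moves the aroyl group from oxygen to the acetyl carbon and gives the 1,3-diketone F5. Catalytic p-TsOH in refluxing toluene cyclodehydrates F5 to 23.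

2. **Step 4.** The iodinating agent may oxidise the para-methoxyphenol (oxidative demethylation towards a quinone) in competition with substitution. The product may also lose iodine under light.

   Fallback: an anionic instead of an electrophilic iodination, which sets out from 7 and rejoins at 8. MOMCl and i-Pr2NEt in CH2Cl2 give 1-(methoxymethoxy)-2,3,4,5-tetramethoxybenzene F6. n-BuLi in THF (−78 → 0 °C) removes the only ring proton, flanked by two coordinating oxygens, in a directed ortho-metalation and gives the aryllithium F7. Iodine converts it into 1-iodo-2-(methoxymethoxy)-3,4,5,6-tetramethoxybenzene F8. Dilute HCl in MeOH at 40 °C removes the acetal and gives 8.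

3. **Step 9.** Oxidative addition into the electron-rich, ortho-substituted C–Br bond may be slow, so that the alkyne is consumed by oxidative dimerisation before coupling.

   Fallback: a palladium-free one-carbon homologation, which sets out from 16 and rejoins at 19, bypassing 18 and step 10. n-BuLi in THF at −78 °C gives (3-benzyloxy-2,4,5-trimethoxyphenyl)lithium F9. DMF followed by dilute HCl gives 3-benzyloxy-2,4,5-trimethoxybenzaldehyde F10. Dimethyl (1-diazo-2-oxopropyl)phosphonate with K2CO3 in MeOH at rt (Seyferth–Gilbert homologation with the Ohira–Bestmann reagent) converts the aldehyde into 19.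

**Further compounds**

F1 | step 11 | 1-(2-hydroxy-3,4,5,6-tetramethoxyphenyl)ethanone | CC(=O)c1c(O)c(OC)c(OC)c(OC)c1OC
F2 | step 11 | (3-benzyloxy-2,4,5-trimethoxyphenyl)magnesium bromide | Br[Mg]c1cc(OC)c(OC)c(OCc2ccccc2)c1OC
F3 | step 11 | 3-benzyloxy-2,4,5-trimethoxybenzoic acid | OC(=O)c1cc(OC)c(OC)c(OCc2ccccc2)c1OC
F4 | step 11 | 2-acetyl-3,4,5,6-tetramethoxyphenyl 3-benzyloxy-2,4,5-trimethoxybenzoate | CC(=O)c1c(OC(=O)c2cc(OC)c(OC)c(OCc3ccccc3)c2OC)c(OC)c(OC)c(OC)c1OC
F5 | step 11 | 1-(3-benzyloxy-2,4,5-trimethoxyphenyl)-3-(2-hydroxy-3,4,5,6-tetramethoxyphenyl)propane-1,3-dione | O=C(CC(=O)c1cc(OC)c(OC)c(OCc2ccccc2)c1OC)c1c(O)c(OC)c(OC)c(OC)c1OC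
F6 | step 4 | 1-(methoxymethoxy)-2,3,4,5-tetramethoxybenzene | COCOc1cc(OC)c(OC)c(OC)c1OC
F7 | step 4 | [2-(methoxymethoxy)-3,4,5,6-tetramethoxyphenyl]lithium | [Li]c1c(OCOC)c(OC)c(OC)c(OC)c1OC
F8 | step 4 | 1-iodo-2-(methoxymethoxy)-3,4,5,6-tetramethoxybenzene | COCOc1c(I)c(OC)c(OC)c(OC)c1OC
F9 | step 9 | (3-benzyloxy-2,4,5-trimethoxyphenyl)lithium | [Li]c1cc(OC)c(OC)c(OCc2ccccc2)c1OC
F10 | step 9 | 3-benzyloxy-2,4,5-trimethoxybenzaldehyde | O=Cc1cc(OC)c(OC)c(OCc2ccccc2)c1OC
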